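**Retrosynthetic overview** (locants are those of quinic acid, C1 = quaternary carbon)
1. Last bond: the ester between (E)-caffeic acid (as diacetate acid chloride) and the tertiary C1–OH of 3,4-O-isopropylidene-1,5-quinide, whose only free hydroxyl is that at C1; aqueous acid then opens lactone, acetal and phenol acetates.
2. The quinide comes from a protected 3-dehydroquinate by equatorial hydride delivery to C3 and acid-driven acetal transposition/lactonisation.
3. Key disconnection: C1–C2 and C5–C6 of the carbocycle, both made in one Lewis-acid cascade from an enol-pyruvate silane (C6 nucleophile, C1 electrophile) and a dioxolane-fused 3-alkoxycyclobutanone that holds C2–C3(=O)–C4–C5 closed by a temporary C2–C5 bond. Strain release unmasks a C2 enolate/C5 oxocarbenium dipole, in the polarity by which phosphoenolpyruvate and erythrose 4-phosphate give 3-dehydroquinate in the shikimate pathway.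
4. Enabling feature: in the six-membered ring the quaternary α-hydroxy-acid carbon C1 with its neighbour CH2 (C6) is a pyruvate unit, and C3–O and C5–O stand 1,3 across C4, so that at the 3-keto level C2–C5 is a β-alkoxy ketone, the retron of a 3-alkoxycyclobutanone. The trans 4,5-diol lets a temporary dioxolane on O4/O5 steer both the bond that breaks and the face of attack at C5.
5. Ring order: dioxolane (bought) → cyclobutanone ([2+2], dechlorination, enzymatic resolution) → cyclohexanone (key step) → lactone and cis-dioxolane (protection) → both opened at the end; the arene comes with caffeic acid.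

Key step: step 5

Remark: 2,2-dimethyl-1,3-dioxole (1) is taken to be a catalogue chemical; its double bond is the electron-rich cis-enediol ether needed for the ketene cycloaddition.

Step 1
Reactants: 1 2,2-dimethyl-1,3-dioxole; 2 trichloroacetyl chloride
Product: 4 rac-(1R,5S)-7,7-dichloro-3,3-dimethyl-2,4-dioxabicyclo[3.2.0]heptan-6-one (cis-fused), via dichloroketene 3 (not isolated)
Conditions: Zn–Cu couple, Et2O/DME, 0 °C to rt, slow addition of 2
Reagents that add atoms: none
Why: Dichloroketene, formed by zinc dechlorination of 2, adds to the electron-rich cis-enediol ether 1 in a thermal ketene–alkene [2+2] cycloaddition; the alkene is symmetric so there is no regiochemical issue, suprafacial addition gives the cis ring fusion, and DME ties up ZnCl2 so that the acetal should survive.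

Step 2
Reactants: 4 rac-(1R,5S)-7,7-dichloro-3,3-dimethyl-2,4-dioxabicyclo[3.2.0]heptan-6-one
Product: 5 rac-(1S,5S)-3,3-dimethyl-2,4-dioxabicyclo[3.2.0]heptan-6-one
Conditions: Zn, NH4Cl, MeOH, 0 °C to rt
Reagents that add atoms: none
Why: Zinc reduction of an α,α-dichloroketone (via the zinc enolate, protonated by NH4Cl) removes both chlorines under near-neutral conditions that should leave the acetal and the strained ketone intact; no stereocentre is touched.

Step 3
Reactants: 5 rac-(1S,5S)-3,3-dimethyl-2,4-dioxabicyclo[3.2.0]heptan-6-one
Product: 6 (1S,5S)-3,3-dimethyl-2,4-dioxabicyclo[3.2.0]heptan-6-one (the enantiomer left unreduced)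
Conditions: alcohol dehydrogenase from a commercial panel (one that leaves 6 unreduced), NAD+ (cat.), i-PrOH (10 vol%), phosphate buffer pH 7.5, 30 °C, run to just past half conversion; chromatography
Reagents that add atoms: none
Why: Enzymatic kinetic resolution by enantiomer-selective ketone reduction: the chosen dehydrogenase delivers hydride to the carbonyl face that is the open convex face only in the (1R,5R) ketone, which should be reduced to the (6S) alcohol, while the (1S,5S) ketone 6, whose α-carbon becomes C4 of the target, is recovered; this fixes the absolute configuration of the route.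

Step 4
Reactants: 7 methyl pyruvate
Product: 8 methyl 2-[(trimethylsilyl)oxy]prop-2-enoate
Conditions: Me3SiCl, Et3N, DMAP (cat.), Et2O, 0 °C to rt; distillation
Reagents that add atoms: chlorotrimethylsilane, C[Si](C)(C)Cl
Why: Soft enolisation and O-silylation of the α-keto ester (silyl enol ether formation) gives the enol-pyruvate equivalent, nucleophilic at CH2 and a latent electrophile at the carbonyl carbon.

Step 5
Reactants: 6 (1S,5S)-3,3-dimethyl-2,4-dioxabicyclo[3.2.0]heptan-6-one; 8 methyl 2-[(trimethylsilyl)oxy]prop-2-enoate
Product: 11 methyl (1R,4S,5R)-4,5-O-isopropylidene-3-oxo-1-[(trimethylsilyl)oxy]cyclohexane-1-carboxylate (protected 3-dehydroquinate), via zwitterion 9 (not isolated), via open-chain adduct 10 (not isolated)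
Conditions: 8 (2 equiv), EtAlCl2 (20 mol%), CH2Cl2, −78 to −40 °C; Et3N, then aq. NaHCO3
Reagents that add atoms: none
Why: EtAlCl2 activates the cyclobutanone carbonyl and the acetal oxygen on the β-carbon pushes out the exocyclic C5–C2 bond, so that ring strain is exchanged for a C2=C3 aluminium enolate and a dioxolanylium ion at C5 (9); the CH2 terminus of enol silane 8 (C6) adds to C5 to give silyloxocarbenium ion 10, and the enolate carbon C2 then attacks C1 in a 6-(enolendo)-exo-trig aldol closure that forms the only new ring, the cyclohexanone, with the silyl group kept on the C1 oxygen. The closest known reaction type is the Lewis-acid-promoted formal [4+2] cycloaddition of 3-alkoxycyclobutanones with silyl enol ethers to 3-alkoxy-5-silyloxycyclohexanones, and the polarity (enol pyruvate onto an aldehyde-level carbon, then enolate onto the pyruvate ketone) is that by which phosphoenolpyruvate and erythrose 4-phosphate are turned into 3-dehydroquinate in the shikimate pathway. C4 is carried over unchanged from 6; C5 is set by attack of 8 on the five-membered cation anti to the C4 side chain, which gives the trans-dioxolane and so the trans 4,5-diol; C1 is set in a chair transition state that keeps the fused dioxolane and the CO2Me group equatorial and the C1–O bond axial, as in the non-enzymatic aldol closure that leads to 3-dehydroquinate. The step needs cleavage of the CH2-side bond and not of the ring-fusion bond, which is secured because the donating oxygen sits in the fused dioxolane, where its lone pair overlaps with the exocyclic C–CH2 bond but is close to orthogonal to the endocyclic fusion bond; it also needs 8 to outrun self-condensation, which the low standing concentration of the zwitterion and an excess of 8 should provide.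

Step 6
Reactants: 11 methyl (1R,4S,5R)-4,5-O-isopropylidene-3-oxo-1-[(trimethylsilyl)oxy]cyclohexane-1-carboxylate
Product: 12 methyl (1S,3R,4R,5R)-3-hydroxy-4,5-O-isopropylidene-1-[(trimethylsilyl)oxy]cyclohexane-1-carboxylate (methyl 4,5-O-isopropylidene-1-O-trimethylsilylquinate)
Conditions: LiBH(s-Bu)3 (L-Selectride), THF, −78 °C; then H2O
Reagents that add atoms: none
Why: Ketone reduction with a bulky borohydride: the ring is locked by the trans-fused dioxolane and the axial face of C3 is shielded by the axial C1–OSiMe3 group, so hydride should enter equatorially and give the axial 3-OH, cis to O4 and to O1 as in quinic acid; the ester is not reduced at −78 °C.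

Step 7
Reactants: 12 methyl 4,5-O-isopropylidene-1-O-trimethylsilylquinate
Product: 13 3,4-O-isopropylidene-1,5-quinide (quinic acid 1,5-lactone with the acetonide on the cis 3,4-diol and a free tertiary 1-OH)
Conditions: TsOH·H2O (10 mol%), acetone, H2O (1.5 equiv), rt; then toluene, reflux, MeOH distilled off
Reagents that add atoms: none
Why: Acid catalysis removes the tertiary silyl ether, moves the isopropylidene group from the strained trans-4,5 position to the cis-3,4 diol through the O4-bound oxocarbenium ion (acetal migration under thermodynamic control) and then closes the γ-lactone from the freed 5-OH onto the cis ester (transesterification driven by removal of MeOH); no stereocentre changes.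

Step 8
Reactants: 14 (E)-caffeic acid
Product: 15 (E)-3,4-di-O-acetylcaffeic acid
Conditions: Ac2O, pyridine, DMAP (cat.), rt; then H2O
Reagents that add atoms: acetic anhydride, CC(=O)OC(C)=O
Why: Acetylation of both phenols (nucleophilic catalysis by DMAP) masks the catechol for the acid chloride stage; the mixed anhydride at the carboxyl group is hydrolysed on work-up.

Step 9
Reactants: 15 (E)-3,4-di-O-acetylcaffeic acid
Product: 16 (E)-3,4-di-O-acetylcaffeoyl chloride
Conditions: (COCl)2, DMF (cat.), CH2Cl2, 0 °C to rt
Reagents that add atoms: oxalyl chloride, O=C(Cl)C(Cl)=O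
Why: Acid chloride formation through the chloroiminium (Vilsmeier-type) species; the (E)-alkene and the aryl acetates are inert.

Step 10
Reactants: 13 3,4-O-isopropylidene-1,5-quinide; 16 (E)-3,4-di-O-acetylcaffeoyl chloride
Product: 17 1-O-[(E)-3,4-di-O-acetylcaffeoyl]-3,4-O-isopropylidene-1,5-quinide
Conditions: pyridine, DMAP (0.2 equiv), CH2Cl2, rt to 40 °C
Reagents that add atoms: none
Why: DMAP-catalysed acylation (acylpyridinium intermediate) of the only free hydroxyl, the hindered tertiary C1–OH on the open face of the bicyclic lactone; the C1 stereocentre is not touched.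

Step 11
Reactants: 17 1-O-[(E)-3,4-di-O-acetylcaffeoyl]-3,4-O-isopropylidene-1,5-quinide
Product: 18 1-O-caffeoylquinic acid
Conditions: 1 M aq. HCl/THF (1:3), rt
Reagents that add atoms: water, O
Why: Acid hydrolysis cleaves the acetal, the two aryl acetates and the bridged lactone, while the cinnamate-type ester on the tertiary carbinol is the slowest to hydrolyse and no base is present that could cause acyl migration or alkene isomerisation; all four stereocentres are kept.

**Compound list**
1 | 2,2-dimethyl-1,3-dioxole | CC1(C)OC=CO1 | starting material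
2 | trichloroacetyl chloride | ClC(Cl)(Cl)C(Cl)=O | starting material
3 | dichloroketene | ClC(Cl)=C=O | intermediate (not isolated)
4 | rac-(1R,5S)-7,7-dichloro-3,3-dimethyl-2,4-dioxabicyclo[3.2.0]heptan-6-one, cis-fused (racemate, both enantiomers written) | O=C1C(Cl)(Cl)[C@@H]2OC(C)(C)O[C@H]12.O=C1C(Cl)(Cl)[C@H]2OC(C)(C)O[C@@H]12 | intermediate
5 | rac-(1S,5S)-3,3-dimethyl-2,4-dioxabicyclo[3.2.0]heptan-6-one (racemate, both enantiomers written) | O=C1C[C@@H]2OC(C)(C)O[C@H]12.O=C1C[C@H]2OC(C)(C)O[C@@H]12 | intermediate
6 | (1S,5S)-3,3-dimethyl-2,4-dioxabicyclo[3.2.0]heptan-6-one | O=C1C[C@@H]2OC(C)(C)O[C@H]12 | intermediate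
7 | methyl pyruvate | CC(=O)C(=O)OC | starting material
8 | methyl 2-[(trimethylsilyl)oxy]prop-2-enoate | C=C(O[Si](C)(C)C)C(=O)OC | intermediate
9 | ring-opened zwitterion: EtAlCl2-bound enolate of the methyl ketone side chain on a 2,2-dimethyl-1,3-dioxolan-4-ylium ring, side-chain carbon configured as in 6 | C=C(O[Al-](Cl)(Cl)CC)[C@H]1OC(C)(C)[O+]=C1 | intermediate (not isolated)
10 | open-chain adduct: trans-4,5-disubstituted dioxolane carrying the aluminium enolate and the O-silylated 2-oxopropanoate (silyloxocarbenium) chain | C=C(O[Al-](Cl)(Cl)CC)[C@H]1OC(C)(C)O[C@@H]1CC(=[O+][Si](C)(C)C)C(=O)OC | intermediate (not isolated)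
11 | methyl (1R,4S,5R)-4,5-O-isopropylidene-3-oxo-1-[(trimethylsilyl)oxy]cyclohexane-1-carboxylate (trans-fused dioxolane; C1–OSi cis to O4, CO2Me cis to O5) | C[Si](C)(C)O[C@]1(C(=O)OC)C[C@H]2OC(C)(C)O[C@@H]2C(=O)C1 | intermediate
12 | methyl (1S,3R,4R,5R)-3-hydroxy-4,5-O-isopropylidene-1-[(trimethylsilyl)oxy]cyclohexane-1-carboxylate (3-OH cis to O4 and O1) | C[Si](C)(C)O[C@]1(C(=O)OC)C[C@H]2OC(C)(C)O[C@@H]2[C@H](O)C1 | intermediate
13 | 3,4-O-isopropylidene-1,5-quinide | O[C@]1(C(=O)O2)C[C@@H]2[C@@H]3OC(C)(C)O[C@@H]3C1 | intermediate
14 | (E)-caffeic acid | OC(=O)/C=C/c1ccc(O)c(O)c1 | starting material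
15 | (E)-3,4-di-O-acetylcaffeic acid | CC(=O)Oc1ccc(/C=C/C(O)=O)cc1OC(C)=O | intermediate
16 | (E)-3,4-di-O-acetylcaffeoyl chloride | CC(=O)Oc1ccc(/C=C/C(Cl)=O)cc1OC(C)=O | intermediate
17 | 1-O-[(E)-3,4-di-O-acetylcaffeoyl]-3,4-O-isopropylidene-1,5-quinide | CC(=O)Oc1ccc(/C=C/C(=O)O[C@]2(C(=O)O3)C[C@@H]3[C@@H]4OC(C)(C)O[C@@H]4C2)cc1OC(C)=O | intermediate
18 | 1-O-caffeoylquinic acid | O=C(/C=C/c1ccc(O)c(O)c1)O[C@]1(C(=O)O)C[C@@H](O)[C@H](O)[C@H](O)C1 | target

**Step count and risks**
Total step count: 11. Longest linear sequence: 8 steps (1, 2, 3, 5, 6, 7, 10, 11).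

Steps most likely to fail:

Step 5. The cascade may be diverted by Lewis-acid cleavage of the acetal, by opening of the ring-fusion bond, by syn attack on the cation, or by loss of the silyl group from the open-chain adduct before it closes to the trans-fused ring. The fallback makes the same two bonds from an open-chain form of the dipole. It sets out from 6: acid-catalysed methanolysis (MeOH, PPTS, rt; the retro-aldol opening typical of 3-alkoxycyclobutanones) should give 1-[(4S)-5-methoxy-2,2-dimethyl-1,3-dioxolan-4-yl]ethan-1-one F1. Kinetic enolisation on the methyl side (LiN(i-Pr)2, Me3SiCl, THF, −78 °C) should give the enol silane {[1-((4R)-5-methoxy-2,2-dimethyl-1,3-dioxolan-4-yl)ethenyl]oxy}(trimethyl)silane F2. Slow addition of F2 to 8 and Me3SiOTf (10 mol%) in CH2Cl2 at −78 °C ionises the methoxy acetal; 8 adds to the dioxolanylium ion anti to the side chain, and intramolecular Mukaiyama aldol closure of the internal enol silane onto the silyloxocarbenium ion returns to the route at 11.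

Step 3. The dehydrogenase may not discriminate the enantiomers of 5 well enough (both reduced, or neither). The fallback moves the resolution to the alcohol. It sets out from 5: NaBH4 (MeOH, −20 °C) should give by attack on the convex face the racemic all-cis alcohol rac-(1S,5R,6R)-3,3-dimethyl-2,4-dioxabicyclo[3.2.0]heptan-6-ol F3. Lipase-catalysed acylation (Burkholderia cepacia lipase, vinyl acetate, t-BuOMe, 30 °C) should acetylate the (6R) enantiomer, in line with the empirical enantiopreference of lipases for secondary alcohols, to give (1S,5S,6R)-3,3-dimethyl-2,4-dioxabicyclo[3.2.0]heptan-6-yl acetate F4, which is separated from the unreacted (6S) alcohol. K2CO3/MeOH should give (1S,5R,6R)-3,3-dimethyl-2,4-dioxabicyclo[3.2.0]heptan-6-ol F5, and oxidation with Dess–Martin periodinane returns to the route at 6.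

Step 7. Lactonisation of the methyl ester may stay incomplete, or the acetal may scramble between the 3,4- and 4,5-positions. The fallback takes all protecting groups off and puts the needed ones on again. It sets out from 12: aqueous HCl (2 M, 60 °C) should hydrolyse silyl ether, acetal and methyl ester to (−)-quinic acid F6, which on heating with 2,2-dimethoxypropane and TsOH·H2O in acetone should give the acetonide lactone by the standard procedure and so return to the route at 13.

**Further compounds**
F1 | step 5 | 1-[(4S)-5-methoxy-2,2-dimethyl-1,3-dioxolan-4-yl]ethan-1-one (mixture at the methoxy carbon) | COC1OC(C)(C)O[C@@H]1C(C)=O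
F2 | step 5 | {[1-((4R)-5-methoxy-2,2-dimethyl-1,3-dioxolan-4-yl)ethenyl]oxy}(trimethyl)silane | COC1OC(C)(C)O[C@@H]1C(=C)O[Si](C)(C)C
F3 | step 3 | rac-(1S,5R,6R)-3,3-dimethyl-2,4-dioxabicyclo[3.2.0]heptan-6-ol, all-cis (racemate, both enantiomers written) | O[C@@H]1C[C@@H]2OC(C)(C)O[C@H]12.O[C@H]1C[C@H]2OC(C)(C)O[C@@H]12
F4 | step 3 | (1S,5S,6R)-3,3-dimethyl-2,4-dioxabicyclo[3.2.0]heptan-6-yl acetate | CC(=O)O[C@@H]1C[C@@H]2OC(C)(C)O[C@H]12
F5 | step 3 | (1S,5R,6R)-3,3-dimethyl-2,4-dioxabicyclo[3.2.0]heptan-6-ol | O[C@@H]1C[C@@H]2OC(C)(C)O[C@H]12
F6 | step 7 | (−)-quinic acid | O[C@]1(C(=O)O)C[C@@H](O)[C@H](O)[C@H](O)C1
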